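The target is the C4→C6′ hydroarylation dimer of one chromene, 16, so everything rests on cutting the C3=C4 olefin of the 2,2-dimethyl-2H-pyran fused to the hexasubstituted benzene ring A. Ring-closing metathesis of diene 14, a 2-vinylaryl 1,1-dimethylallyl ether whose oxygen (O1) is flanked by the C8 prenyl group and the vinyl-bearing C4a, forms this bond and the pyran ring in one operation. The flanking groups block the Claisen escape of the ether, and the C2 gem-dimethyl group assists closure. The olefin is then used twice: it persists in the upper half and, protonated by a chiral acid, becomes the C3–C4 unit and the (R)-stereocenter of the lower chroman.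

Key step: step 10

Remark: which antipode of the chiral acid delivers the (R) centre in step 12 cannot be fixed on paper; it is assigned from the configuration of the dimer that the first run gives.

Step 1
Reactants: 1 (E)-3,4',5-trimethoxystilbene
Product: 2 1,3-dimethoxy-5-[2-(4-methoxyphenyl)ethyl]benzene
Conditions: H2 (1 atm), 10% Pd/C, EtOAc, rt
Reagents that add atoms: none
Why: Catalytic hydrogenation of the stilbene olefin over Pd/C should be clean, since aryl methyl ethers and the arenes are inert under these conditions.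

Step 2
Reactants: 2 1,3-dimethoxy-5-[2-(4-methoxyphenyl)ethyl]benzene
Product: 4 2,6-dimethoxy-4-[2-(4-methoxyphenyl)ethyl]benzaldehyde, via aryllithium 3 (not isolated)
Conditions: n-BuLi, THF, 0 °C to rt; DMF, 0 °C; H2O
Reagents that add atoms: N,N-dimethylformamide (DMF) CN(C)C=O
Why: Directed ortho-metalation should take place at the C–H between the two methoxy groups, which is doubly coordinated and far more acidic than any position of the mono-alkoxy ring, and formylation of the aryllithium with DMF gives the aldehyde.

Step 3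
Reactants: 4 2,6-dimethoxy-4-[2-(4-methoxyphenyl)ethyl]benzaldehyde
Product: 5 2,6-dihydroxy-4-[2-(4-hydroxyphenyl)ethyl]benzaldehyde
Conditions: BBr3, CH2Cl2, −78 °C to rt; H2O
Reagents that add atoms: none
Why: BBr3 cleavage of aryl methyl ethers should remove all three methyl groups at this stage, where no olefin or silyl ether is yet present, the two ortho ethers being cleaved fastest through chelation to the formyl oxygen.

Step 4
Reactants: 5 2,6-dihydroxy-4-[2-(4-hydroxyphenyl)ethyl]benzaldehyde
Product: 6 2-(tert-butyldimethylsilyloxy)-6-hydroxy-4-[2-[4-(tert-butyldimethylsilyloxy)phenyl]ethyl]benzaldehyde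
Conditions: TBSCl (2.1 equiv), imidazole, DMF, 0 °C
Reagents that add atoms: tert-butyldimethylsilyl chloride (TBSCl) CC(C)(C)[Si](C)(C)Cl
Why: Phenol silylation should take the remote 4'-OH first and then one of the two equivalent ortho hydroxyls, after which the last hydroxyl is locked in a hydrogen bond to the formyl group and shielded, so the reaction should stop at the bis-silyl ether.

Step 5
Reactants: 7 2-methylbut-3-en-2-ol
Product: 9 tert-butyl 2-methylbut-3-en-2-yl carbonate, via lithium alkoxide 8 (not isolated)
Conditions: n-BuLi, THF, −78 °C to 0 °C; Boc2O, 0 °C to rt; H2O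
Reagents that add atoms: di-tert-butyl dicarbonate (Boc2O) CC(C)(C)OC(=O)OC(=O)OC(C)(C)C
Why: Acylation of the lithium alkoxide of a tertiary alcohol with Boc2O is a standard way to make the mixed carbonate.

Step 6
Reactants: 6 2-(tert-butyldimethylsilyloxy)-6-hydroxy-4-[2-[4-(tert-butyldimethylsilyloxy)phenyl]ethyl]benzaldehyde; 9 tert-butyl 2-methylbut-3-en-2-yl carbonate
Product: 10 2-(tert-butyldimethylsilyloxy)-6-(2-methylbut-3-en-2-yloxy)-4-[2-[4-(tert-butyldimethylsilyloxy)phenyl]ethyl]benzaldehyde
Conditions: Pd(PPh3)4 (5 mol%), THF, 0 °C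
Reagents that add atoms: none
Why: Tsuji–Trost O-allylation: zerovalent palladium ionises the tertiary allylic carbonate, the released tert-butoxide deprotonates the only free phenol, and the phenoxide attacks the more substituted terminus of the 1,1-dimethyl-π-allyl complex under kinetic control to give the tertiary aryl ether.

Step 7
Reactants: 10 2-(tert-butyldimethylsilyloxy)-6-(2-methylbut-3-en-2-yloxy)-4-[2-[4-(tert-butyldimethylsilyloxy)phenyl]ethyl]benzaldehyde
Product: 12 6-(tert-butyldimethylsilyloxy)-2-hydroxy-3-(3-methylbut-2-enyl)-4-[2-[4-(tert-butyldimethylsilyloxy)phenyl]ethyl]benzaldehyde, via cyclohexadienone 11 (not isolated)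
Conditions: PhMe, 110 °C
Reagents that add atoms: none
Why: Aromatic Claisen rearrangement ([3,3]) can only deliver the allyl unit to the single free ortho carbon (the other bears the formyl group), and allyl inversion turns the 1,1-dimethylallyl ether into a prenyl group between the phenethyl chain and the oxygen that will become O1, before enolisation to the phenol.

Step 8
Reactants: 12 6-(tert-butyldimethylsilyloxy)-2-hydroxy-3-(3-methylbut-2-enyl)-4-[2-[4-(tert-butyldimethylsilyloxy)phenyl]ethyl]benzaldehyde; 9 tert-butyl 2-methylbut-3-en-2-yl carbonate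
Product: 13 6-(tert-butyldimethylsilyloxy)-2-(2-methylbut-3-en-2-yloxy)-3-(3-methylbut-2-enyl)-4-[2-[4-(tert-butyldimethylsilyloxy)phenyl]ethyl]benzaldehyde
Conditions: Pd(PPh3)4 (10 mol%), THF, 0 °C, short reaction time
Reagents that add atoms: none
Why: The same Tsuji–Trost etherification on the phenol freed in step 7 should still give the tertiary ether, because the phenoxide attacks the tertiary allyl terminus under kinetic control, and the run is stopped early so that zerovalent palladium does not re-ionise the product to the linear prenyl ether.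

Step 9
Reactants: 13 6-(tert-butyldimethylsilyloxy)-2-(2-methylbut-3-en-2-yloxy)-3-(3-methylbut-2-enyl)-4-[2-[4-(tert-butyldimethylsilyloxy)phenyl]ethyl]benzaldehyde
Product: 14 1-(tert-butyldimethylsilyloxy)-2-ethenyl-3-(2-methylbut-3-en-2-yloxy)-4-(3-methylbut-2-enyl)-5-[2-[4-(tert-butyldimethylsilyloxy)phenyl]ethyl]benzene
Conditions: Ph3PCH3Br (1.6 equiv), KOtBu (1.5 equiv), THF, 0 °C to rt
Reagents that add atoms: methyltriphenylphosphonium bromide C[P+](c1ccccc1)(c1ccccc1)c1ccccc1.[Br-]
Why: Wittig methylenation with the small non-stabilised ylide should convert even this 2,6-disubstituted benzaldehyde, and the silyl ethers and the tertiary allyl ether tolerate the base at this temperature when no excess alkoxide is present.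

Step 10
Reactants: 14 1-(tert-butyldimethylsilyloxy)-2-ethenyl-3-(2-methylbut-3-en-2-yloxy)-4-(3-methylbut-2-enyl)-5-[2-[4-(tert-butyldimethylsilyloxy)phenyl]ethyl]benzene
Product: 15 5-(tert-butyldimethylsilyloxy)-2,2-dimethyl-8-(3-methylbut-2-enyl)-7-[2-[4-(tert-butyldimethylsilyloxy)phenyl]ethyl]-2H-chromene
Conditions: second-generation Grubbs catalyst RuCl2(=CHPh)(SIMes)(PCy3) (5 mol%), CH2Cl2 (0.01 M), 40 °C
Reagents that add atoms: none
Why: Ring-closing olefin metathesis: the ruthenium alkylidene loads onto one of the two terminal olefins, cyclises onto the other through a ruthenacyclobutane and expels ethylene, so the C3=C4 bond and the pyran ring are formed in one catalytic cycle. The closest known reaction type is the ring-closing metathesis of 2-vinylaryl 1,1-dimethylallyl ethers to 2,2-dimethyl-2H-chromenes. The ring closes as a six-membered ring with both olefin carbons inside it, so only the cis olefin can form, and the gem-dimethyl group at C2 favours the reactive conformer (Thorpe–Ingold effect). No stereocenter is created. The step needs chemoselectivity for the two monosubstituted olefins over the trisubstituted prenyl olefin, including a conceivable seven-membered closure onto the C8 prenyl group; this is secured by the much slower metathesis of trisubstituted olefins and the kinetic preference for the six-membered ring. The tertiary allyl ether must also survive, which the substituted ortho positions (C8 prenyl, C4a vinyl) and the low temperature should ensure, since an ortho-Claisen shift has no productive outlet there.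

Step 11
Reactants: 15 5-(tert-butyldimethylsilyloxy)-2,2-dimethyl-8-(3-methylbut-2-enyl)-7-[2-[4-(tert-butyldimethylsilyloxy)phenyl]ethyl]-2H-chromene
Product: 16 7-[2-(4-hydroxyphenyl)ethyl]-2,2-dimethyl-8-(3-methylbut-2-enyl)-2H-chromen-5-ol
Conditions: TBAF, AcOH, THF, 0 °C
Reagents that add atoms: none
Why: Fluoride cleaves both aryl silyl ethers under buffered, non-acidic conditions that leave the acid-sensitive chromene and the prenyl group untouched.

Step 12
Reactants: 16 7-[2-(4-hydroxyphenyl)ethyl]-2,2-dimethyl-8-(3-methylbut-2-enyl)-2H-chromen-5-ol (two molecules)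
Product: 18 (4R)-4-[5-hydroxy-7-[2-(4-hydroxyphenyl)ethyl]-2,2-dimethyl-8-(3-methylbut-2-enyl)-2H-chromen-6-yl]-7-[2-(4-hydroxyphenyl)ethyl]-2,2-dimethyl-8-(3-methylbut-2-enyl)chroman-5-ol, via ortho-quinone methide 17 (not isolated)
Conditions: 3,3'-bis(2,4,6-triisopropylphenyl)-1,1'-binaphthyl-2,2'-diyl N-triflylphosphoramide (10 mol%, one enantiomer, chosen for (R)-18), CH2Cl2, −40 °C, stopped at partial conversion, 16 recovered
Reagents that add atoms: none
Why: Proposed new method: asymmetric Brønsted acid-catalysed hydroarylative homodimerisation of a 2H-chromen-5-ol, in which the chiral acid protonates C3 of one molecule of 16 (an ortho-hydroxystyrene and the only strongly basic olefin) to give the ortho-quinone methide 17 held in a hydrogen-bonded ion pair, while the phosphoramide oxygen binds the 5-OH of a second molecule and delivers its ortho carbon C6 (the only free position of that ring, activated by the 5-OH and by O1 para to it) to one face of C4, the face being chosen by the 3,3'-aryl groups of the catalyst, which sets the single stereocenter; the closest known reaction type is the chiral phosphoric acid-catalysed enantioselective Friedel–Crafts addition of phenols, naphthols and indoles to ortho-quinone methides generated in situ from ortho-hydroxystyrenes or ortho-hydroxybenzyl alcohols, and since neither prenyl group has a free ortho hydroxyl no acid-induced chroman formation can compete.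

Compound list
1 | (E)-3,4',5-trimethoxystilbene, commercial | COc1ccc(/C=C/c2cc(OC)cc(OC)c2)cc1 | starting material
2 | 1,3-dimethoxy-5-[2-(4-methoxyphenyl)ethyl]benzene | COc1ccc(CCc2cc(OC)cc(OC)c2)cc1 | intermediate
3 | [2,6-dimethoxy-4-[2-(4-methoxyphenyl)ethyl]phenyl]lithium (not isolated) | COc1ccc(CCc2cc(OC)c([Li])c(OC)c2)cc1 | intermediate
4 | 2,6-dimethoxy-4-[2-(4-methoxyphenyl)ethyl]benzaldehyde | COc1ccc(CCc2cc(OC)c(C=O)c(OC)c2)cc1 | intermediate
5 | 2,6-dihydroxy-4-[2-(4-hydroxyphenyl)ethyl]benzaldehyde | O=Cc1c(O)cc(CCc2ccc(O)cc2)cc1O | intermediate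
6 | 2-(tert-butyldimethylsilyloxy)-6-hydroxy-4-[2-[4-(tert-butyldimethylsilyloxy)phenyl]ethyl]benzaldehyde | O=Cc1c(O)cc(CCc2ccc(O[Si](C)(C)C(C)(C)C)cc2)cc1O[Si](C)(C)C(C)(C)C | intermediate
7 | 2-methylbut-3-en-2-ol, commercial | C=CC(C)(C)O | starting material
8 | lithium 2-methylbut-3-en-2-olate (not isolated) | C=CC(C)(C)O[Li] | intermediate
9 | tert-butyl 2-methylbut-3-en-2-yl carbonate | C=CC(C)(C)OC(=O)OC(C)(C)C | intermediate
10 | 2-(tert-butyldimethylsilyloxy)-6-(2-methylbut-3-en-2-yloxy)-4-[2-[4-(tert-butyldimethylsilyloxy)phenyl]ethyl]benzaldehyde | O=Cc1c(OC(C)(C)C=C)cc(CCc2ccc(O[Si](C)(C)C(C)(C)C)cc2)cc1O[Si](C)(C)C(C)(C)C | intermediate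
11 | 2-formyl-3-(tert-butyldimethylsilyloxy)-6-(3-methylbut-2-enyl)-5-[2-[4-(tert-butyldimethylsilyloxy)phenyl]ethyl]cyclohexa-2,4-dien-1-one, racemic at C6 (not isolated) | O=CC1=C(O[Si](C)(C)C(C)(C)C)C=C(CCc2ccc(O[Si](C)(C)C(C)(C)C)cc2)C(CC=C(C)C)C1=O | intermediate
12 | 6-(tert-butyldimethylsilyloxy)-2-hydroxy-3-(3-methylbut-2-enyl)-4-[2-[4-(tert-butyldimethylsilyloxy)phenyl]ethyl]benzaldehyde | O=Cc1c(O)c(CC=C(C)C)c(CCc2ccc(O[Si](C)(C)C(C)(C)C)cc2)cc1O[Si](C)(C)C(C)(C)C | intermediate
13 | 6-(tert-butyldimethylsilyloxy)-2-(2-methylbut-3-en-2-yloxy)-3-(3-methylbut-2-enyl)-4-[2-[4-(tert-butyldimethylsilyloxy)phenyl]ethyl]benzaldehyde | O=Cc1c(OC(C)(C)C=C)c(CC=C(C)C)c(CCc2ccc(O[Si](C)(C)C(C)(C)C)cc2)cc1O[Si](C)(C)C(C)(C)C | intermediate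
14 | 1-(tert-butyldimethylsilyloxy)-2-ethenyl-3-(2-methylbut-3-en-2-yloxy)-4-(3-methylbut-2-enyl)-5-[2-[4-(tert-butyldimethylsilyloxy)phenyl]ethyl]benzene | C=Cc1c(OC(C)(C)C=C)c(CC=C(C)C)c(CCc2ccc(O[Si](C)(C)C(C)(C)C)cc2)cc1O[Si](C)(C)C(C)(C)C | intermediate
15 | 5-(tert-butyldimethylsilyloxy)-2,2-dimethyl-8-(3-methylbut-2-enyl)-7-[2-[4-(tert-butyldimethylsilyloxy)phenyl]ethyl]-2H-chromene | CC(C)=CCc1c(CCc2ccc(O[Si](C)(C)C(C)(C)C)cc2)cc(O[Si](C)(C)C(C)(C)C)c2c1OC(C)(C)C=C2 | intermediate
16 | 7-[2-(4-hydroxyphenyl)ethyl]-2,2-dimethyl-8-(3-methylbut-2-enyl)-2H-chromen-5-ol | CC(C)=CCc1c(CCc2ccc(O)cc2)cc(O)c2c1OC(C)(C)C=C2 | intermediate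
17 | 7-[2-(4-hydroxyphenyl)ethyl]-2,2-dimethyl-8-(3-methylbut-2-enyl)-2,3-dihydro-5H-chromen-5-one, ortho-quinone methide tautomer of 16 protonated at C3 (not isolated) | O=C1C=C(CCc2ccc(O)cc2)C(CC=C(C)C)=C2OC(C)(C)CC=C12 | intermediate
18 | (4R)-4-[5-hydroxy-7-[2-(4-hydroxyphenyl)ethyl]-2,2-dimethyl-8-(3-methylbut-2-enyl)-2H-chromen-6-yl]-7-[2-(4-hydroxyphenyl)ethyl]-2,2-dimethyl-8-(3-methylbut-2-enyl)chroman-5-ol | CC(C)=CCc1c(CCc2ccc(O)cc2)c([C@H]2CC(C)(C)Oc3c(CC=C(C)C)c(CCc4ccc(O)cc4)cc(O)c32)c(O)c2c1OC(C)(C)C=C2 | target

Total step count: 12.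
Longest linear sequence: 11 steps (from 1 through steps 1 to 4 and 6 to 12); step 5 is a side branch that makes reagent 9.

Steps most likely to fail

Step 12 (proposed new method). The chiral anion may discriminate the two faces of C4 poorly. The olefinic C3 of a second chromene may compete with C6 as the nucleophile. The dimer, which still holds a chromene and a free C6–H, may be alkylated further. The fallback sets out from 16 and uses only known chemistry. An achiral Brønsted acid (diphenyl phosphate, 5 mol%, CH2Cl2, 0 °C, partial conversion) should bring about the ordinary acid-catalysed Friedel–Crafts hydroarylation of the styrene-type olefin by the phenol and give the racemic dimer F1. The enantiomers of F1 would then be separated by preparative HPLC on an amylose tris(3,5-dimethylphenylcarbamate) stationary phase, which comes back to the route at 18. The (R)-enantiomer would be identified by comparing its ECD spectrum with calculation.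

Step 8. Etherification of the doubly flanked phenol may stall, and zerovalent palladium may re-ionise the tertiary ether and drain it to the linear prenyl ether. The fallback sets out from 12 and replaces the π-allyl chemistry by a two-stage propargyl route. Copper-catalysed alkylation with 3-chloro-3-methylbut-1-yne (CuCl2·2H2O 1 mol%, DBU, MeCN, 0 °C) should give the 1,1-dimethylpropargyl ether F2, which cannot re-ionise under these conditions. Semihydrogenation over Pd/CaCO3 poisoned with Pb(OAc)2 (quinoline, H2, EtOAc, rt) then comes back to the route at 13.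

Step 4. Site discrimination may be lost through over-silylation of the hydrogen-bonded hydroxyl or incomplete silylation of the first ortho hydroxyl. The fallback sets out from 5 and differentiates the oxygens one at a time. TBSCl (1.0 equiv), imidazole, DMF, −20 °C should silylate only the remote phenol to give the 4'-mono-silyl ether F3. Mono-etherification of one of the two equivalent ortho hydroxyls with 9 and Pd(PPh3)4 (THF, 0 °C), the second hydroxyl being held back by its hydrogen bond, gives the hydroxy ether F4. Silylation of the remaining hydroxyl with TBSOTf, 2,6-lutidine, CH2Cl2, −78 °C comes back to the route at 10.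

Further compounds
F1 | step 12 | racemic 4-[5-hydroxy-7-[2-(4-hydroxyphenyl)ethyl]-2,2-dimethyl-8-(3-methylbut-2-enyl)-2H-chromen-6-yl]-7-[2-(4-hydroxyphenyl)ethyl]-2,2-dimethyl-8-(3-methylbut-2-enyl)chroman-5-ol | CC(C)=CCc1c(CCc2ccc(O)cc2)c(C2CC(C)(C)Oc3c(CC=C(C)C)c(CCc4ccc(O)cc4)cc(O)c32)c(O)c2c1OC(C)(C)C=C2
F2 | step 8 | 6-(tert-butyldimethylsilyloxy)-2-(2-methylbut-3-yn-2-yloxy)-3-(3-methylbut-2-enyl)-4-[2-[4-(tert-butyldimethylsilyloxy)phenyl]ethyl]benzaldehyde | O=Cc1c(OC(C)(C)C#C)c(CC=C(C)C)c(CCc2ccc(O[Si](C)(C)C(C)(C)C)cc2)cc1O[Si](C)(C)C(C)(C)C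
F3 | step 4 | 2,6-dihydroxy-4-[2-[4-(tert-butyldimethylsilyloxy)phenyl]ethyl]benzaldehyde | O=Cc1c(O)cc(CCc2ccc(O[Si](C)(C)C(C)(C)C)cc2)cc1O
F4 | step 4 | 2-hydroxy-6-(2-methylbut-3-en-2-yloxy)-4-[2-[4-(tert-butyldimethylsilyloxy)phenyl]ethyl]benzaldehyde | O=Cc1c(O)cc(CCc2ccc(O[Si](C)(C)C(C)(C)C)cc2)cc1OC(C)(C)C=C
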